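**Retrosynthetic overview**

1. The two catechols are unmasked last from a tetramethyl ether. Before that, the C3' methylene of each 1,2,2-trimethylcyclopentyl ring is traced back to a ketone (Wolff–Kishner), giving a C2-symmetric bis(3-aryl-2,2,3-trimethylcyclopentanone).
2. Each cyclopentanone is cut at C1'–C2' (aryl-bearing quaternary carbon to gem-dimethyl carbon) and at C4'–C5' (the CH2 next to the aryl-bearing carbon and its CH2 neighbour). This is a two-directional, catalytic enantioselective [3+2] annulation of an achiral, flat bis(isopropenyl)bibenzyl with a 1,1-dimethyl-2-siloxyallyl cation. Both five-membered rings, all four quaternary carbons and both stereocentres form in this one operation; the arenes are bought and no other ring is made.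
3. Enabling feature: in each cyclopentane, C1' is benzylic to an arene with an ortho oxygen (it can be a stabilised tertiary cation) and is bonded to the gem-dimethyl carbon C2'. With a temporary carbonyl at C3', the unit C2'–C3'–C4' is an oxyallyl cation and C1'–C5' is an isopropenylarene.
4. The bis(isopropenyl)bibenzyl comes from 3-bromo-4,5-dimethoxybenzaldehyde (McMurry homocoupling of two molecules, diimide reduction, double Suzuki–Miyaura coupling). The siloxyallyl precursor comes from 3-hydroxy-3-methylbutan-2-one (acetylation, silyl enol ether formation).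

Key step: step 6

Remark on the chemistry: the chiral catalyst of step 6 is taken to be an arylpyrrolidine tert-leucine squaramide (the squaric acid diamide of 3,5-bis(trifluoromethyl)aniline and the tert-leucine amide of a 2-arylpyrrolidine). Its sense of induction cannot be assigned in advance; the catalyst antipode that leads to the (R,R)-diketone, and hence to the (S,S)-target, is assumed to be identified in a preliminary run and used.

**Step 1**
Reactants: 1 3-bromo-4,5-dimethoxybenzaldehyde
Product: 2 (E)-1,2-bis(3-bromo-4,5-dimethoxyphenyl)ethene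
Conditions: TiCl4, Zn, THF, reflux
Reagents that add atoms: 3-bromo-4,5-dimethoxybenzaldehyde (second molecule of 1), O=Cc1cc(Br)c(OC)c(OC)c1
Why: McMurry reductive homocoupling joins two molecules of aldehyde 1 at their carbonyl carbons on low-valent titanium (pinacolate formation, then deoxygenation) and should give the symmetrical stilbene (mainly E; the geometry is erased in step 2), with aryl bromides and methyl ethers tolerated.

**Step 2**
Reactants: 2 (E)-1,2-bis(3-bromo-4,5-dimethoxyphenyl)ethene
Product: 3 1,2-bis(3-bromo-4,5-dimethoxyphenyl)ethane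
Conditions: TsNHNH2 (excess, in portions), NaOAc, THF/H2O, reflux
Reagents that add atoms: none
Why: Diimide reduction transfers H2 to the stilbene C=C by concerted syn addition and cannot hydrogenolyse the two C–Br bonds needed in step 3.

**Step 3**
Reactants: 3 1,2-bis(3-bromo-4,5-dimethoxyphenyl)ethane
Product: 4 1,2-bis[3,4-dimethoxy-5-(prop-1-en-2-yl)phenyl]ethane
Conditions: isopropenylboronic acid pinacol ester (3 equiv), PdCl2(dppf) (5 mol %), K2CO3, 1,4-dioxane/H2O, 90 °C
Reagents that add atoms: isopropenylboronic acid pinacol ester, CC(=C)B1OC(C)(C)C(C)(C)O1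
Why: Double Suzuki–Miyaura coupling of an aryl bromide with an alkenyl boronate (one boronate per C–Br bond) is reliable with one ortho substituent and should give the achiral bis(α-methylstyrene).

**Step 4**
Reactants: 5 3-hydroxy-3-methylbutan-2-one
Product: 6 2-methyl-3-oxobutan-2-yl acetate
Conditions: Ac2O, Et3N, DMAP (cat.), CH2Cl2, rt to 40 °C
Reagents that add atoms: acetic anhydride, CC(=O)OC(C)=O
Why: DMAP-catalysed acylation of a tertiary α-ketol installs the leaving group of the later allyl cation.

**Step 5**
Reactants: 6 2-methyl-3-oxobutan-2-yl acetate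
Product: 7 2-methyl-3-(trimethylsilyloxy)but-3-en-2-yl acetate
Conditions: TMSOTf, Et3N, CH2Cl2, 0 °C; non-aqueous work-up, distillation
Reagents that add atoms: trimethylsilyl trifluoromethanesulfonate, C[Si](C)(C)OS(=O)(=O)C(F)(F)F
Why: Soft enolisation (silyl enol ether formation) can only occur toward the methyl group because the other α-carbon is fully substituted, and the less acidic acetate is left alone.

**Step 6**
Reactants: 4 1,2-bis[3,4-dimethoxy-5-(prop-1-en-2-yl)phenyl]ethane; 7 2-methyl-3-(trimethylsilyloxy)but-3-en-2-yl acetate
Product: 9 (3R,3'R)-3,3'-[ethane-1,2-diylbis(2,3-dimethoxy-5,1-phenylene)]bis(2,2,3-trimethylcyclopentan-1-one), via mono-annulated keto-alkene 8 (not isolated)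
Conditions: 7 (3 equiv, slow addition), chiral squaramide hydrogen-bond donor (20 mol %), TMSOTf (20 mol %), t-BuOMe/CH2Cl2, −78 °C; then aq. NaHCO3
Reagents that add atoms: none
Why: Proposed new method: the squaramide-activated silyl triflate ionises the tertiary allylic acetate of 7 to a 1,1-dimethyl-2-siloxyallyl cation; the terminal CH2 of an isopropenyl group of 4 attacks its unsubstituted terminus (first C–C bond, no stereocentre), the resulting tertiary benzylic cation, stabilised by the ortho-methoxy arene, is captured by the tetrasubstituted silyl enol ether carbon (second C–C bond), and the silyl group leaves as TMSOAc while TMSOTf returns to the cycle; the same sequence with a second molecule of 7 at the other isopropenyl group converts 8 into 9. The closest known reaction types are the Lewis-acid-promoted stepwise [3+2] cyclopentannulation of α-methylstyrenes with 2-siloxyallyl halides (and with oxyallyl cations generated with Fe2(CO)9), which gives racemic 3-aryl-2,2,3-trimethylcyclopentanones with this regiochemistry, and the squaramide/silyl triflate co-catalysed enantioselective (4+3) cycloadditions of siloxyallyl cations and enantioconvergent SN1 allylations of tertiary carbocations; what is new is enantiocontrol of a [3+2] closure on a 1,1-disubstituted styrene, run twice in one molecule. Each cyclopentanone ring closes in the second bond formation by attack of the enol ether carbon on the planar benzylic cation, formally a 5-(enolendo)-exo-trig closure with the enol ether double bond inside the new ring; this mode is strained for enolate alkylations but is the established closing step of stepwise oxyallyl [3+2] annulations, because an open cation needs no backside trajectory. Each quaternary stereocentre arises in this closure and is controlled by the chiral squaramide-bound triflate of the contact ion pair, which shields one face of the cation; the two ends react independently, so the minor sense of induction should be diverted mainly into the meso diketone, which is separable from 9. The step needs regioselectivity (alkene CH2 to the primary allyl terminus, secured by sterics and by formation of the tetrasubstituted enol ether), C- over O-closure (secured by O-silylation) and chemoselectivity for the isopropenyl groups over the dimethoxyarene, over proton loss from the cation and over self-trapping of the cation by 7 (secured by the nucleophilic 1,1-disubstituted alkene, the non-basic medium at low temperature and the slow addition of 7).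

**Step 7**
Reactants: 9 (3R,3'R)-3,3'-[ethane-1,2-diylbis(2,3-dimethoxy-5,1-phenylene)]bis(2,2,3-trimethylcyclopentan-1-one)
Product: 11 1,2-bis{3,4-dimethoxy-5-[(1S)-1,2,2-trimethylcyclopentyl]phenyl}ethane, via bis-hydrazone 10 (not isolated)
Conditions: N2H4·H2O, KOH, diethylene glycol, 130 °C, then 200 °C with removal of water
Reagents that add atoms: none
Why: Wolff–Kishner reduction (Huang-Minlon procedure) removes the temporary carbonyls, as in the conversion of 2,2,3-trimethyl-3-arylcyclopentanones into the parent cyclopentanes; the quaternary stereocentres carry no hydrogen and cannot epimerise (the descriptor changes from R to S only because the CIP priorities change when the carbonyl is removed).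

**Step 8**
Reactants: 11 1,2-bis{3,4-dimethoxy-5-[(1S)-1,2,2-trimethylcyclopentyl]phenyl}ethane
Product: 13 5,5'-(ethane-1,2-diyl)bis{3-[(1S)-1,2,2-trimethylcyclopentyl]benzene-1,2-diol} (target), via bis-bromoborole 12 (not isolated)
Conditions: BBr3 (8 equiv), CH2Cl2, −78 °C to rt; then H2O, 0 °C, under argon
Reagents that add atoms: none
Why: Lewis-acid cleavage of aryl methyl ethers by BBr3 (O-complexation, bromide attack at methyl) frees both catechols after hydrolysis of the cyclic boron esters and does not touch the all-carbon quaternary centres.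

**Compound list**

1 | 3-bromo-4,5-dimethoxybenzaldehyde | O=Cc1cc(Br)c(OC)c(OC)c1 | starting material
2 | (E)-1,2-bis(3-bromo-4,5-dimethoxyphenyl)ethene | COc1cc(/C=C/c2cc(Br)c(OC)c(OC)c2)cc(Br)c1OC | intermediate
3 | 1,2-bis(3-bromo-4,5-dimethoxyphenyl)ethane | COc1cc(CCc2cc(Br)c(OC)c(OC)c2)cc(Br)c1OC | intermediate
4 | 1,2-bis[3,4-dimethoxy-5-(prop-1-en-2-yl)phenyl]ethane | CC(=C)c1cc(CCc2cc(OC)c(OC)c(C(C)=C)c2)cc(OC)c1OC | intermediate
5 | 3-hydroxy-3-methylbutan-2-one | CC(=O)C(C)(C)O | starting material
6 | 2-methyl-3-oxobutan-2-yl acetate | CC(=O)OC(C)(C)C(C)=O | intermediate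
7 | 2-methyl-3-(trimethylsilyloxy)but-3-en-2-yl acetate | CC(=O)OC(C)(C)C(=C)O[Si](C)(C)C | intermediate
8 | (3R)-3-{5-[2-(3,4-dimethoxy-5-(prop-1-en-2-yl)phenyl)ethyl]-2,3-dimethoxyphenyl}-2,2,3-trimethylcyclopentan-1-one (mono-annulated keto-alkene, not isolated) | CC1(C)C(=O)CC[C@]1(C)c1cc(CCc2cc(OC)c(OC)c(C(C)=C)c2)cc(OC)c1OC | intermediate
9 | (3R,3'R)-3,3'-[ethane-1,2-diylbis(2,3-dimethoxy-5,1-phenylene)]bis(2,2,3-trimethylcyclopentan-1-one) | CC1(C)C(=O)CC[C@]1(C)c1cc(CCc2cc(OC)c(OC)c([C@@]3(C)CCC(=O)C3(C)C)c2)cc(OC)c1OC | intermediate
10 | bis-hydrazone of 9 (both C=O replaced by C=N–NH2, quaternary centres unchanged, not isolated) | CC1(C)C(=NN)CC[C@]1(C)c1cc(CCc2cc(OC)c(OC)c([C@@]3(C)CCC(=NN)C3(C)C)c2)cc(OC)c1OC | intermediate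
11 | 1,2-bis{3,4-dimethoxy-5-[(1S)-1,2,2-trimethylcyclopentyl]phenyl}ethane | CC1(C)CCC[C@]1(C)c1cc(CCc2cc(OC)c(OC)c([C@@]3(C)CCCC3(C)C)c2)cc(OC)c1OC | intermediate
12 | 1,2-bis{2-bromo-7-[(1S)-1,2,2-trimethylcyclopentyl]-1,3,2-benzodioxaborol-5-yl}ethane (bis-bromoborole, not isolated) | CC1(C)CCC[C@]1(C)c1cc(CCc2cc3OB(Br)Oc3c([C@@]4(C)CCCC4(C)C)c2)cc2OB(Br)Oc12 | intermediate
13 | 5,5'-(ethane-1,2-diyl)bis{3-[(1S)-1,2,2-trimethylcyclopentyl]benzene-1,2-diol} | CC1(C)CCC[C@]1(C)c1cc(CCc2cc(O)c(O)c([C@@]3(C)CCCC3(C)C)c2)cc(O)c1O | target

**Step count**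

Total steps: 8. Longest linear sequence: 6 (steps 1, 2, 3, 6, 7, 8); steps 4 and 5 form a two-step side branch.

**Steps most likely to fail**

1. Step 6 (Proposed new method). What may go wrong: weak enantiofacial discrimination in the ring closure because the catalyst-bound counter-anion is remote from the internal cation, proton loss from the benzylic cation instead of closure, or consumption of the allyl cation by its own silyl enol ether precursor. Fallback with known chemistry, setting out from 4 and returning at 9: the two-directional annulation is run without chiral control under the established Lewis-acid cyclopentannulation conditions (ZnCl2, CH2Cl2, −78 to 0 °C) with 3-bromo-3-methyl-2-(trimethylsilyloxy)but-1-ene F1, which is made from commercial 3-bromo-3-methylbutan-2-one with TMSOTf and Et3N. This should give the diketone as a mixture of 9, its enantiomer (3S,3'S)-diketone F2 and the meso (3R,3'S)-diketone F3. The meso isomer is removed by chromatography or crystallisation, and the racemic pair is resolved by preparative HPLC on a chiral stationary phase to give 9.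

2. Step 7. What may go wrong: slow hydrazone formation at a carbonyl flanked by a quaternary carbon, and partial cleavage of aryl methyl ethers by hot alkali, leading to incomplete or unclean deoxygenation. Fallback, setting out from 9 and returning at 11, avoids addition to the carbonyl: enolisation toward the only available CH2 (KHMDS, PhNTf2, THF, −78 °C) should give the bis(enol triflate) 1,2-bis{3,4-dimethoxy-5-[(1S)-1,5,5-trimethyl-4-(trifluoromethanesulfonyloxy)cyclopent-3-en-1-yl]phenyl}ethane F4. Palladium-catalysed formate reduction (Pd(OAc)2, PPh3, Bu3N, HCO2H, DMF, 60 °C) should give the bis(cyclopentene) 1,2-bis{3,4-dimethoxy-5-[(1S)-1,5,5-trimethylcyclopent-3-en-1-yl]phenyl}ethane F5, and hydrogenation (H2, Pd/C, EtOAc) should give 11.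

3. Step 2. What may go wrong: incomplete transfer of hydrogen to the conjugated, electron-rich stilbene because diimide disproportionates faster than it reduces; a switch to catalytic hydrogenation would risk hydrodebromination. Fallback, setting out from 1 and returning at 3, builds the ethane bridge by benzylic coupling instead of through the stilbene: reduction of 1 (NaBH4, MeOH, 0 °C) should give (3-bromo-4,5-dimethoxyphenyl)methanol F6, bromination (PBr3, CH2Cl2, 0 °C) should give 1-bromo-5-(bromomethyl)-2,3-dimethoxybenzene F7, and Wurtz-type reductive homocoupling of two molecules of the benzylic bromide with SmI2 (THF, rt), which leaves aryl bromides untouched, should give 3.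

**Further compounds**

F1 | step 6 | 3-bromo-3-methyl-2-(trimethylsilyloxy)but-1-ene | CC(C)(Br)C(=C)O[Si](C)(C)C
F2 | step 6 | (3S,3'S)-3,3'-[ethane-1,2-diylbis(2,3-dimethoxy-5,1-phenylene)]bis(2,2,3-trimethylcyclopentan-1-one) | CC1(C)C(=O)CC[C@@]1(C)c1cc(CCc2cc(OC)c(OC)c([C@]3(C)CCC(=O)C3(C)C)c2)cc(OC)c1OC
F3 | step 6 | meso (3R,3'S)-3,3'-[ethane-1,2-diylbis(2,3-dimethoxy-5,1-phenylene)]bis(2,2,3-trimethylcyclopentan-1-one) | CC1(C)C(=O)CC[C@]1(C)c1cc(CCc2cc(OC)c(OC)c([C@]3(C)CCC(=O)C3(C)C)c2)cc(OC)c1OC
F4 | step 7 | 1,2-bis{3,4-dimethoxy-5-[(1S)-1,5,5-trimethyl-4-(trifluoromethanesulfonyloxy)cyclopent-3-en-1-yl]phenyl}ethane | CC1(C)C(OS(=O)(=O)C(F)(F)F)=CC[C@]1(C)c1cc(CCc2cc(OC)c(OC)c([C@@]3(C)CC=C(OS(=O)(=O)C(F)(F)F)C3(C)C)c2)cc(OC)c1OC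
F5 | step 7 | 1,2-bis{3,4-dimethoxy-5-[(1S)-1,5,5-trimethylcyclopent-3-en-1-yl]phenyl}ethane | CC1(C)C=CC[C@]1(C)c1cc(CCc2cc(OC)c(OC)c([C@@]3(C)CC=CC3(C)C)c2)cc(OC)c1OC
F6 | step 2 | (3-bromo-4,5-dimethoxyphenyl)methanol | COc1cc(CO)cc(Br)c1OC
F7 | step 2 | 1-bromo-5-(bromomethyl)-2,3-dimethoxybenzene | COc1cc(CBr)cc(Br)c1OC
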